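Noon's last reading holds less product than spring's, 48.0% against 101% of both substrates charged, yet more excess of left-handed product, 26.7% against 8.44%. Before choosing the next run, we therefore write the balance of coupling partner.

| setting | noon | spring | elm | larch |
|---|---|---|---|---|
| left-handed substrate | 0.40 M | 0.40 M | 0.40 M | 0.40 M |
| right-handed substrate | 0.40 M | 0.40 M | 0.40 M | 0.40 M |
| coupling partner | 1.1 equiv | 4.4 equiv | 2.20 equiv | 2.20 equiv |
| temperature | 55 °C | 68 °C | 75 °C | 60 °C |
| remark | run made earlier | run made earlier |  |  |
| time |  |  | 150 min | 50 min |

| run | time / min | left-handed product / % | right-handed product / % |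
|---|---|---|---|
| noon | 3.00 | 13.4 | 4.9 |
| noon | 8.00 | 19.3 | 9.2 |
| noon | 15.0 | 26.3 | 11.0 |
| noon | 40.0 | 30.4 | 17.6 |
| spring | 10.0 | 49.4 | 41.9 |
| spring | 20.0 | 49.7 | 45.3 |
| spring | 30.0 | 53.7 | 46.9 |
| spring | 40.0 | 54.6 | 46.1 |

(each reading ± 1 percentage point)

- the winner by excess of left-handed product over right-handed product; "neither" if no more than 2 percentage points parts them (elm / larch / neither)
- excess of left-handed product over right-handed product at the end, elm
- excess of left-handed product over right-handed product at the end, larch

- coupling partner is single-handed; left-handed substrate and right-handed substrate are mirror images of each other, charged as a racemate, each of them at the stated concentration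
- an excess is the difference of the two amounts in percent of their sum
- an excess is below zero if the other one leads
- the handed part of coupling partner does not stay in what it makes, so the products of the two hands are mirror images too

We call spare partner the coupling partner charged less both substrates charged. For elm and larch:

spare = [coupling partner] − [left-handed substrate] − [right-handed substrate] = 0.880 M − 0.800 M = 0.0800 M

Noon's spare is −0.360 M, so there coupling partner is the limiting reagent. Spring's is 0.960 M. In elm and larch, spare is 10.0% of the substrates charged. If the two products are the one use of coupling partner, free coupling partner stays ahead of the unreacted substrates by spare throughout the run. We keep 2.20 equiv, choose between elm and larch, and watch that difference. Our balance gives no figure for the excess, so for that we have the forecast: elm wins, with 22% for elm and 14% for larch, on the ground that “Its partner is only just sufficient, so the slow tail gives racemisation time to feed remaining right-handed substrate into left-handed”.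

Elm gives 28.8% and larch 17.1%, so the winner is elm.

    left-handed substrate ⇌ achiral form (K = 0.350, k = 0.0120 min⁻¹, Ea = 113 kJ mol⁻¹, ΔH = −32.0 kJ mol⁻¹)
    coupling partner ⇌ dormant form (K = 4.90, k = 0.00780 min⁻¹, Ea = 109 kJ mol⁻¹, ΔH = −21.0 kJ mol⁻¹)
    coupling partner + right-handed substrate → right-handed product (k = 0.110 L mol⁻¹ min⁻¹, Ea = 53.0 kJ mol⁻¹)
    right-handed substrate ⇌ achiral form (K = 0.350, k = 0.0120 min⁻¹, Ea = 113 kJ mol⁻¹, ΔH = −32.0 kJ mol⁻¹)
    coupling partner + left-handed substrate → left-handed product (k = 0.310 L mol⁻¹ min⁻¹, Ea = 63.0 kJ mol⁻¹)
    (constants at 60 °C)

At 150 min, elm holds 0.0952 M of dormant form, more than its spare of 0.0800 M. Spare less dormant form is thus −0.0152 M, and elm's coupling partner stands at 2.24% of its charge. A neighbour of larch charged with 5.50 equiv has a spare of 1.40 M against 0.454 M of dormant form, and its excess of left-handed product is 2.38%.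

The numbers in the tables are calculated for an exercise, noise included.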